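**Remark on the chemistry:** the target SMILES defines no stereo element; the hindered biaryl axis is taken as configurationally unassigned, so no step has to control stereochemistry.

## Retrosynthetic overview

1. Numbering: ring B (quinone) = C1(=O), C2(OMe), C3(H), C4(=O); ring A = C4a, C5(H), C6(Me), C7(Me), C8(aryl), C8a; ring C = 2,4,5-trimethoxyphenyl. The target comes from a 3-methoxy-1-naphthol (OH on C4, H on C1) by a late phenol-to-para-quinone oxidation that adds the C1 oxygen.
2. Ring B is disconnected to an aryl diazomethyl ketone and methoxyacetylene by a Danheiser benzannulation: C1–C2, C3–C4 and C4–C4a form in one operation, and C1–C8a arises in the same flask by the Wolff shift.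
3. Enabling feature: on ring B the oxygens on C4 and C2 are meta to each other with C3–H between them, which is the pattern a ketene carbonyl and an ynol ether deliver; on ring A, C8 is blocked by ring C, so C4a–H is the only position where ring B can close.
4. The diazoketone comes from the biaryl carboxylic acid, and this from Suzuki coupling of a salicylaldehyde triflate (ortho-formylation of 2,3-dimethylphenol) with 2,4,5-trimethoxyphenylboronic acid.
5. Ring order: rings A and C are bought and joined in step 3; ring B is the only ring built (step 7) and is then oxidised (step 8).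

Key step: step 7

## Route

Step 1
Reactants: 1 2,3-dimethylphenol
Product: 2 2-hydroxy-3,4-dimethylbenzaldehyde
Conditions: MgCl2, Et3N, paraformaldehyde, MeCN, reflux; aq. HCl work-up
Reagents that add atoms: paraformaldehyde (reacts as formaldehyde), C=O
Why: Casnati–Skattebøl ortho-formylation, in which the magnesium phenoxide delivers formaldehyde to the only free ortho position of 1 and a second formaldehyde oxidises the benzylic alkoxide by Oppenauer-type hydride transfer.

Step 2
Reactants: 2 2-hydroxy-3,4-dimethylbenzaldehyde
Product: 3 6-formyl-2,3-dimethylphenyl trifluoromethanesulfonate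
Conditions: Tf2O, pyridine, CH2Cl2, 0 °C
Reagents that add atoms: trifluoromethanesulfonic anhydride, O=S(=O)(OS(=O)(=O)C(F)(F)F)C(F)(F)F
Why: O-sulfonylation of the phenol with Tf2O and pyridine gives the aryl triflate, and the aldehyde is inert under these conditions.

Step 3
Reactants: 3 6-formyl-2,3-dimethylphenyl trifluoromethanesulfonate; 4 (2,4,5-trimethoxyphenyl)boronic acid
Product: 5 3,4-dimethyl-2-(2,4,5-trimethoxyphenyl)benzaldehyde
Conditions: Pd(OAc)2 (2 mol %), SPhos (4 mol %), K3PO4, toluene/H2O (10:1), 90 °C
Reagents that add atoms: none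
Why: Suzuki–Miyaura coupling, in which the ortho-formyl group speeds oxidative addition of the C–OTf bond to zerovalent palladium and the bulky, electron-rich SPhos ligand permits transmetalation and reductive elimination to the tri-ortho-substituted biaryl.

Step 4
Reactants: 5 3,4-dimethyl-2-(2,4,5-trimethoxyphenyl)benzaldehyde
Product: 6 3,4-dimethyl-2-(2,4,5-trimethoxyphenyl)benzoic acid
Conditions: NaClO2, NaH2PO4, 2-methyl-2-butene, t-BuOH/H2O, rt
Reagents that add atoms: sodium chlorite, [Na+].[O-]Cl=O
Why: Pinnick oxidation converts the aldehyde selectively into the acid, while 2-methyl-2-butene scavenges the HOCl that could otherwise chlorinate electron-rich ring C.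

Step 5
Reactants: 6 3,4-dimethyl-2-(2,4,5-trimethoxyphenyl)benzoic acid
Product: 8 2-diazo-1-[3,4-dimethyl-2-(2,4,5-trimethoxyphenyl)phenyl]ethan-1-one, via acid chloride 7 (not isolated)
Conditions: (COCl)2, DMF (cat.), CH2Cl2, 0 °C to rt; evaporate; then Me3SiCHN2 (2 equiv), THF/MeCN, 0 °C to rt
Reagents that add atoms: oxalyl chloride, O=C(Cl)C(=O)Cl; (trimethylsilyl)diazomethane, C[Si](C)(C)C=[N+]=[N-]
Why: Acid chloride formation followed by C-acylation of (trimethylsilyl)diazomethane with loss of Me3SiCl (Arndt–Eistert-type diazoketone synthesis) gives the diazomethyl ketone without a Lewis acid that could close 7 onto ring C.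

Step 6
Reactants: 9 2-chloro-1,1-dimethoxyethane (chloroacetaldehyde dimethyl acetal)
Product: 11 methoxyacetylene (methoxyethyne), via sodium methoxyacetylide 10 (not isolated)
Conditions: NaNH2 (3 equiv), liquid NH3, −33 °C; evaporate NH3; then cold saturated aq. NaCl, distil (bp about 23 °C) into a cold trap, use at once
Reagents that add atoms: none
Why: Twofold base-induced elimination (loss of HCl and of MeOH) by NaNH2 gives the acetylide, which is stable in the basic medium and releases the volatile ynol ether on hydrolysis.

Step 7
Reactants: 8 2-diazo-1-[3,4-dimethyl-2-(2,4,5-trimethoxyphenyl)phenyl]ethan-1-one; 11 methoxyacetylene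
Product: 16 3-methoxy-6,7-dimethyl-5-(2,4,5-trimethoxyphenyl)naphthalen-1-ol, via arylketene 12 (not isolated), via cyclobutenone 13 (not isolated), via dienylketene 14 (not isolated), via keto tautomer 15 (not isolated)
Conditions: hν (254 nm, quartz), 11 (4 equiv), degassed ClCH2CH2Cl, sealed vessel, rt; then 80 °C
Reagents that add atoms: none
Why: Light induces a Wolff rearrangement of 8 (loss of N2 with 1,2-shift of ring A, which makes C1–C8a) to arylketene 12, and its C=C bond adds the ynol ether 11 in a [2+2] cycloaddition, the nucleophilic CH terminus going to the ketene carbonyl carbon (C3–C4) and the methoxy-bearing carbon to the ketene alpha carbon (C1–C2), to give cyclobutenone 13. Heating opens 13 by reversible 4π electrocyclic cleavage of its C1–C4 bond to dienylketene 14, which closes by 6π electrocyclisation of the ketene carbon C4 onto C4a and tautomerises through dienone 15 to naphthol 16. The closest known reaction type is the Danheiser benzannulation in its second-generation form, in which aryl diazomethyl ketones and alkoxy- or siloxyalkynes give fused resorcinol monoethers. Ring B is the only ring that remains and it closes by the thermal disrotatory 6π electrocyclisation, the four-membered ring of 13 being temporary. No stereocentre reaches 16, since the sp3 centres of racemic 13 and 15 are lost on ring opening and aromatisation. Two regiochemical demands are met by the substrate: the polarisation of 11 fixes the meta relation of the C4 hydroxyl and the C2 methoxy group, and because C8 carries ring C, C4a–H is the only ortho position of ring A at which closure can be followed by rearomatisation.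

Step 8
Reactants: 16 3-methoxy-6,7-dimethyl-5-(2,4,5-trimethoxyphenyl)naphthalen-1-ol
Product: 17 2-methoxy-6,7-dimethyl-8-(2,4,5-trimethoxyphenyl)naphthalene-1,4-dione
Conditions: K2[ON(SO3)2] (Fremy's salt, 2.5 equiv), KH2PO4 buffer, acetone/H2O, 0 °C to rt
Reagents that add atoms: potassium nitrosodisulfonate, [K+].[K+].[O]N(S(=O)(=O)[O-])S(=O)(=O)[O-]
Why: Teuber oxidation, in which the phenoxy radical of 16 is trapped by a second nitroxyl radical at the free position para to the hydroxyl (C1, further activated by the ortho methoxy group) and loss of imidodisulfonate gives the 1,4-quinone, while the aryl methyl ethers of ring C are not touched.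

## Compound list

1 | 2,3-dimethylphenol | Cc1cccc(O)c1C | starting material
2 | 2-hydroxy-3,4-dimethylbenzaldehyde | Cc1ccc(C=O)c(O)c1C | intermediate
3 | 6-formyl-2,3-dimethylphenyl trifluoromethanesulfonate | Cc1ccc(C=O)c(OS(=O)(=O)C(F)(F)F)c1C | intermediate
4 | (2,4,5-trimethoxyphenyl)boronic acid | COc1cc(OC)c(OC)cc1B(O)O | starting material
5 | 3,4-dimethyl-2-(2,4,5-trimethoxyphenyl)benzaldehyde | Cc1ccc(C=O)c(-c2cc(OC)c(OC)cc2OC)c1C | intermediate
6 | 3,4-dimethyl-2-(2,4,5-trimethoxyphenyl)benzoic acid | Cc1ccc(C(=O)O)c(-c2cc(OC)c(OC)cc2OC)c1C | intermediate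
7 | 3,4-dimethyl-2-(2,4,5-trimethoxyphenyl)benzoyl chloride (not isolated) | Cc1ccc(C(=O)Cl)c(-c2cc(OC)c(OC)cc2OC)c1C | intermediate
8 | 2-diazo-1-[3,4-dimethyl-2-(2,4,5-trimethoxyphenyl)phenyl]ethan-1-one | Cc1ccc(C(=O)C=[N+]=[N-])c(-c2cc(OC)c(OC)cc2OC)c1C | intermediate
9 | 2-chloro-1,1-dimethoxyethane | COC(CCl)OC | starting material
10 | sodium methoxyacetylide (not isolated) | [Na+].[C-]#COC | intermediate
11 | methoxyacetylene | COC#C | intermediate
12 | 2-[3,4-dimethyl-2-(2,4,5-trimethoxyphenyl)phenyl]ethen-1-one, the arylketene (not isolated) | Cc1ccc(C=C=O)c(-c2cc(OC)c(OC)cc2OC)c1C | intermediate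
13 | 4-[3,4-dimethyl-2-(2,4,5-trimethoxyphenyl)phenyl]-3-methoxycyclobut-2-en-1-one, racemic (not isolated) | COC1=CC(=O)C1c1ccc(C)c(C)c1-c1cc(OC)c(OC)cc1OC | intermediate
14 | 4-[3,4-dimethyl-2-(2,4,5-trimethoxyphenyl)phenyl]-3-methoxybuta-1,3-dien-1-one, aryl group and ketene carbon cis across C3=C4 (not isolated) | O=C=C/C(OC)=C\c1ccc(C)c(C)c1-c1cc(OC)c(OC)cc1OC | intermediate
15 | 3-methoxy-6,7-dimethyl-5-(2,4,5-trimethoxyphenyl)naphthalen-1(8aH)-one, racemic (not isolated) | O=C1C=C(OC)C=C2C(-c3cc(OC)c(OC)cc3OC)=C(C)C(C)=CC12 | intermediate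
16 | 3-methoxy-6,7-dimethyl-5-(2,4,5-trimethoxyphenyl)naphthalen-1-ol | COc1cc(O)c2cc(C)c(C)c(-c3cc(OC)c(OC)cc3OC)c2c1 | intermediate
17 | 2-methoxy-6,7-dimethyl-8-(2,4,5-trimethoxyphenyl)naphthalene-1,4-dione | COC1=CC(=O)c2cc(C)c(C)c(-c3cc(OC)c(OC)cc3OC)c2C1=O | target

## Summary

Total step count: 8 (seven on the main line and one for the alkyne partner).
Longest linear sequence: 7 steps (steps 1, 2, 3, 4, 5, 7, 8).

## Steps most likely to fail

**Step 7.** Several processes can divert the cascade.
- The electron-rich biaryl may compete for the light and cause secondary photolysis.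
- The excited diazoketone may react as a carbene with ring C instead of undergoing the Wolff shift.
- The ketene may be captured by the product naphthol (ester formation, reversible by KOH/MeOH) or by ring C before the volatile alkyne adds.

Fallback, from 8 back to 16: the ketene is generated without light and without a free carbene. Silver-catalysed Arndt–Eistert homologation of 8 (PhCO2Ag, Et3N, THF/H2O, rt) should give 2-[3,4-dimethyl-2-(2,4,5-trimethoxyphenyl)phenyl]acetic acid F1. Treatment with (COCl)2 and catalytic DMF in CH2Cl2 should give 2-[3,4-dimethyl-2-(2,4,5-trimethoxyphenyl)phenyl]acetyl chloride F2. Slow addition of Et3N to F2 and excess 11 in toluene at 0 °C, then heating to 80 °C, should form arylketene 12 by dehydrochlorination. It is expected to continue through 13, 14 and 15 to naphthol 16, where the route is rejoined. This fallback answers the photochemical failures only; the ketene cascade itself is unchanged.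

**Step 8.** The oxidant may attack the unhindered position C3, between the hydroxyl and the methoxy group, and lead to an ortho-quinone. The desired position C1 lies peri to the twisted ring C and is shielded against the bulky nitroxyl radical.

Fallback, from 16 back to 17: a two-electron oxidation with a small nucleophile. PhI(OAc)2 (2.2 equiv) in MeOH at 0 °C should give the quinone monoketal 3,4,4-trimethoxy-6,7-dimethyl-5-(2,4,5-trimethoxyphenyl)naphthalen-1(4H)-one F3 by twofold para-methoxylation. Mild hydrolysis (aqueous oxalic acid, THF, rt) should then release quinone 17 without cleaving the vinylogous ester.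

**Step 5.** Three processes threaten the diazoketone synthesis.
- Acid chloride 7 may close by Friedel–Crafts acylation onto ring C to give a fluorenone.
- HCl may cause loss of N2 from 8 and give a chloromethyl ketone.
- Acylation of Me3SiCHN2 by the hindered acid chloride may be incomplete.

Fallback, from 5 back to 8: a diazo transfer that avoids the acid chloride.
- Addition of MeMgBr to aldehyde 5 (THF, −78 °C) should give 1-[3,4-dimethyl-2-(2,4,5-trimethoxyphenyl)phenyl]ethan-1-ol F4 (racemic).
- Dess–Martin periodinane (CH2Cl2, rt) should give 1-[3,4-dimethyl-2-(2,4,5-trimethoxyphenyl)phenyl]ethan-1-one F5.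
- Trifluoroacetylation of its enolate (LiN(SiMe3)2, THF, −78 °C, then CF3CO2CH2CF3) should give 4,4,4-trifluoro-1-[3,4-dimethyl-2-(2,4,5-trimethoxyphenyl)phenyl]butane-1,3-dione F6, which is not isolated.
- Detrifluoroacetylative diazo transfer (MsN3, Et3N, H2O, MeCN, rt) should then give diazoketone 8.

## Further compounds

F1 | step 7 | 2-[3,4-dimethyl-2-(2,4,5-trimethoxyphenyl)phenyl]acetic acid | Cc1ccc(CC(=O)O)c(-c2cc(OC)c(OC)cc2OC)c1C
F2 | step 7 | 2-[3,4-dimethyl-2-(2,4,5-trimethoxyphenyl)phenyl]acetyl chloride | Cc1ccc(CC(=O)Cl)c(-c2cc(OC)c(OC)cc2OC)c1C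
F3 | step 8 | 3,4,4-trimethoxy-6,7-dimethyl-5-(2,4,5-trimethoxyphenyl)naphthalen-1(4H)-one | COC1=CC(=O)c2cc(C)c(C)c(-c3cc(OC)c(OC)cc3OC)c2C1(OC)OC
F4 | step 5 | 1-[3,4-dimethyl-2-(2,4,5-trimethoxyphenyl)phenyl]ethan-1-ol (racemic) | Cc1ccc(C(C)O)c(-c2cc(OC)c(OC)cc2OC)c1C
F5 | step 5 | 1-[3,4-dimethyl-2-(2,4,5-trimethoxyphenyl)phenyl]ethan-1-one | Cc1ccc(C(C)=O)c(-c2cc(OC)c(OC)cc2OC)c1C
F6 | step 5 | 4,4,4-trifluoro-1-[3,4-dimethyl-2-(2,4,5-trimethoxyphenyl)phenyl]butane-1,3-dione | Cc1ccc(C(=O)CC(=O)C(F)(F)F)c(-c2cc(OC)c(OC)cc2OC)c1C
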